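The route rests on excising the C(=CH2) carbon together with its two CH2 arms. In the target this methylidene carbon is bonded to one CH2 that leads to the (E)-CH=CH unit and to another CH2 that is joined to the CH2 beside the acyl ketone on C3 of the 5,6-dihydro-2H-pyran-2-one ring. The unit is brought in as dibromide 10. One telescoped operation forms both flanking C–C bonds: Suzuki–Miyaura allyl–alkenyl coupling of (E)-alkenylboronate 9, then γ-alkylation of the tert-butyl acetoacetate dianion, giving β-keto ester 14. Precursor 9 is a pinacol alkenylboronate on a 1,3-dioxane acetonide that already carries all three chain stereocentres. The pyranone ring is closed afterwards, and the carboxyl group is made last.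

Key step: step 7

Assumption: the 3-acyl-4-hydroxy-5,6-dihydro-2H-pyran-2-one is written as the enol tautomer of the target SMILES; its other tricarbonyl tautomers are the same compound.

Step 1
Reactants: 1 (S)-2-methylbutan-1-ol
Product: 3 ethyl (2E,4S)-4-methylhex-2-enoate, via (S)-2-methylbutanal 2 (not isolated)
Conditions: TEMPO (10 mol %), PhI(OAc)2 (1.1 equiv), CH2Cl2, rt; then Ph3P=CHCO2Et (1.3 equiv), rt
Reagents that add atoms: ethyl (triphenylphosphoranylidene)acetate, CCOC(=O)C=P(c1ccccc1)(c1ccccc1)c1ccccc1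
Why: The TEMPO/PhI(OAc)2 alcohol oxidation stops at the aldehyde and the stabilised ylide then gives the (E)-enoate by Wittig olefination in the same flask, so the volatile, configurationally labile aldehyde 2 is never isolated and the stereocentre of 1 is carried through unchanged.

Step 2
Reactants: 3 ethyl (2E,4S)-4-methylhex-2-enoate
Product: 4 (2E,4S)-4-methylhex-2-en-1-ol
Conditions: iBu2AlH (2.2 equiv), CH2Cl2, −78 °C
Reagents that add atoms: none
Why: Hydride 1,2-reduction of the α,β-unsaturated ester at low temperature should give the (E)-allylic alcohol without touching the alkene or the stereocentre.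

Step 3
Reactants: 4 (2E,4S)-4-methylhex-2-en-1-ol
Product: 5 [(2R,3R)-3-[(2S)-butan-2-yl]oxiran-2-yl]methanol
Conditions: Ti(OiPr)4 (10 mol %), D-(−)-diisopropyl tartrate (12 mol %), t-BuOOH (2 equiv), 4 Å MS, CH2Cl2, −20 °C
Reagents that add atoms: tert-butyl hydroperoxide, CC(C)(C)OO
Why: In the Sharpless asymmetric epoxidation the D-(−)-tartrate catalyst delivers oxygen to the face of the (E)-allylic alcohol that gives the (2R,3R)-trans-epoxide, and this reagent control should override the weak bias of the existing centre.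

Step 4
Reactants: 5 [(2R,3R)-3-[(2S)-butan-2-yl]oxiran-2-yl]methanol
Product: 6 (2S,3R,4S)-2-ethenyl-4-methylhexane-1,3-diol
Conditions: vinylmagnesium bromide (4 equiv), CuI (20 mol %), THF, −30 to −10 °C
Reagents that add atoms: vinylmagnesium bromide, C=C[Mg]Br
Why: In this copper-catalysed Grignard opening of a 2,3-epoxy alcohol the vinyl cuprate should attack C2 by SN2 with inversion, because C3 is shielded by the α-branched sec-butyl group, which gives the anti 2-vinyl-1,3-diol with the carbinol centre untouched.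

Step 5
Reactants: 6 (2S,3R,4S)-2-ethenyl-4-methylhexane-1,3-diol
Product: 7 (4R,5S)-4-[(2S)-butan-2-yl]-5-ethenyl-2,2-dimethyl-1,3-dioxane
Conditions: 2,2-dimethoxypropane (3 equiv), PPTS (5 mol %), CH2Cl2, rt
Reagents that add atoms: 2,2-dimethoxypropane, COC(C)(C)OC
Why: Acid-catalysed transketalisation ties the 1,3-diol into a six-membered acetonide with both ring substituents equatorial, and no stereocentre is involved.

Step 6
Reactants: 7 (4R,5S)-4-[(2S)-butan-2-yl]-5-ethenyl-2,2-dimethyl-1,3-dioxane; 8 4,4,5,5-tetramethyl-2-vinyl-1,3,2-dioxaborolane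
Product: 9 2-[(E)-2-[(4R,5S)-4-[(2S)-butan-2-yl]-2,2-dimethyl-1,3-dioxan-5-yl]ethenyl]-4,4,5,5-tetramethyl-1,3,2-dioxaborolane
Conditions: 8 (3 equiv), second-generation Grubbs catalyst RuCl2(=CHPh)(H2IMes)(PCy3) (5 mol %), CH2Cl2, 40 °C
Reagents that add atoms: none
Why: Olefin cross-metathesis of the terminal alkene with the vinylboronate, driven by loss of ethene, should give the (E)-alkenylboronate because the bulky boronate and the branched allylic carbon disfavour the (Z)-isomer.

Step 7
Reactants: 9 2-[(E)-2-[(4R,5S)-4-[(2S)-butan-2-yl]-2,2-dimethyl-1,3-dioxan-5-yl]ethenyl]-4,4,5,5-tetramethyl-1,3,2-dioxaborolane; 10 3-bromo-2-(bromomethyl)prop-1-ene; 11 tert-butyl acetoacetate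
Product: 14 tert-butyl (8E)-9-[(4R,5S)-4-[(2S)-butan-2-yl]-2,2-dimethyl-1,3-dioxan-5-yl]-6-methylidene-3-oxonon-8-enoate, via allylic bromide 12 (not isolated), via acetoacetate dianion 13 (not isolated)
Conditions: 10 (5 equiv), Pd(PPh3)4 (5 mol %), CsF (3 equiv), THF, 60 °C; filter, evaporate excess 10; then 13 [from 11 (1.5 equiv), LiN(iPr)2 (3 equiv), THF, 0 °C], −78 to 0 °C
Reagents that add atoms: none
Why: Zerovalent palladium inserts into one C–Br bond of 10 to give a 2-(bromomethyl)-π-allyl complex of divalent palladium whose two termini are equivalent, the fluoride-activated boronate 9 transfers its alkenyl group with retention of the (E) geometry, and reductive elimination releases the skipped-diene allylic bromide 12; after the excess of 10 is stripped, the terminal carbanion of dianion 13 displaces the remaining bromide by SN2. The closest known reaction types are the Suzuki–Miyaura allyl–alkenyl coupling and the γ-alkylation of an acetoacetate dianion with an allylic halide. No ring is closed and no stereocentre is created; the three existing centres carry no acidic hydrogen and are not touched. The selectivities needed are mono- over double substitution of 10, secured by its fivefold excess and its removal by evaporation, and γ- over α-alkylation, secured by the far higher nucleophilicity of the terminal carbon of 13. The order is essential, because an enolate alkylated first would leave a monoanion able to cyclise onto the second bromide, whereas the equivalent allyl termini leave no regiochemical question in the coupling.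

Step 8
Reactants: 14 tert-butyl (8E)-9-[(4R,5S)-4-[(2S)-butan-2-yl]-2,2-dimethyl-1,3-dioxan-5-yl]-6-methylidene-3-oxonon-8-enoate; 15 methyl (R)-3-hydroxybutanoate
Product: 17 (2R)-4-methoxy-4-oxobutan-2-yl (8E)-9-[(4R,5S)-4-[(2S)-butan-2-yl]-2,2-dimethyl-1,3-dioxan-5-yl]-6-methylidene-3-oxonon-8-enoate, via acylketene 16 (not isolated)
Conditions: 15 (3 equiv), toluene, 110 °C, t-BuOH distilled off
Reagents that add atoms: none
Why: Thermal loss of tert-butanol from the tert-butyl β-keto ester gives acylketene 16, which the excess secondary alcohol captures (transacetoacetylation), and since the C–O bond at the carbinol of 15 is never broken its (R) configuration is kept.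

Step 9
Reactants: 17 (2R)-4-methoxy-4-oxobutan-2-yl (8E)-9-[(4R,5S)-4-[(2S)-butan-2-yl]-2,2-dimethyl-1,3-dioxan-5-yl]-6-methylidene-3-oxonon-8-enoate
Product: 19 (6R)-4-hydroxy-3-[(6E,8S,9R,10S)-9-hydroxy-8-(hydroxymethyl)-10-methyl-4-methylidenedodec-6-enoyl]-6-methyl-5,6-dihydro-2H-pyran-2-one, via acetonide pyranone 18 (not isolated)
Conditions: KOtBu (1.5 equiv), THF/t-BuOH, 0 °C to rt; then 2 M HCl (aq), rt
Reagents that add atoms: none
Why: In this Lacey–Dieckmann cyclisation the β-keto ester enolate attacks the methyl ester in a 6-exo-trig closure and the product is drained as its stabilised tricarbonyl anion, after which the aqueous acid needed to protonate it also hydrolyses the acetonide, with no stereocentre touched.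

Step 10
Reactants: 19 (6R)-4-hydroxy-3-[(6E,8S,9R,10S)-9-hydroxy-8-(hydroxymethyl)-10-methyl-4-methylidenedodec-6-enoyl]-6-methyl-5,6-dihydro-2H-pyran-2-one
Product: 20 (2R,3E)-2-[(1R,2S)-1-hydroxy-2-methylbutyl]-9-[(6R)-4-hydroxy-6-methyl-2-oxo-5,6-dihydro-2H-pyran-3-yl]-6-methylidene-9-oxonon-3-enoic acid
Conditions: TEMPO (20 mol %), PhI(OAc)2 (2.5 equiv), MeCN/H2O (1:1), 0 °C to rt
Reagents that add atoms: water, O
Why: The oxoammonium-mediated TEMPO/PhI(OAc)2 oxidation in aqueous acetonitrile should oxidise the primary carbinol much faster than the hindered secondary one and carry the aldehyde hydrate on to the acid under mildly acidic conditions that leave the α-stereocentre, the skipped diene and the enolised tricarbonyl alone, the descriptor at the α-carbon changing from S to R only through the change in substituent priority.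

Compound list
1 | (S)-2-methylbutan-1-ol | CC[C@H](C)CO | starting material
2 | (S)-2-methylbutanal | CC[C@H](C)C=O | intermediate
3 | ethyl (2E,4S)-4-methylhex-2-enoate | CC[C@H](C)/C=C/C(=O)OCC | intermediate
4 | (2E,4S)-4-methylhex-2-en-1-ol | CC[C@H](C)/C=C/CO | intermediate
5 | [(2R,3R)-3-[(2S)-butan-2-yl]oxiran-2-yl]methanol | OC[C@H]1O[C@@H]1[C@@H](C)CC | intermediate
6 | (2S,3R,4S)-2-ethenyl-4-methylhexane-1,3-diol | C=C[C@@H](CO)[C@H](O)[C@@H](C)CC | intermediate
7 | (4R,5S)-4-[(2S)-butan-2-yl]-5-ethenyl-2,2-dimethyl-1,3-dioxane | C=C[C@H]1COC(C)(C)O[C@@H]1[C@@H](C)CC | intermediate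
8 | 4,4,5,5-tetramethyl-2-vinyl-1,3,2-dioxaborolane | C=CB1OC(C)(C)C(C)(C)O1 | starting material
9 | 2-[(E)-2-[(4R,5S)-4-[(2S)-butan-2-yl]-2,2-dimethyl-1,3-dioxan-5-yl]ethenyl]-4,4,5,5-tetramethyl-1,3,2-dioxaborolane | CC1(C)OB(/C=C/[C@H]2COC(C)(C)O[C@@H]2[C@@H](C)CC)OC1(C)C | intermediate
10 | 3-bromo-2-(bromomethyl)prop-1-ene | C=C(CBr)CBr | starting material
11 | tert-butyl acetoacetate (tert-butyl 3-oxobutanoate) | CC(=O)CC(=O)OC(C)(C)C | starting material
12 | (4R,5S)-5-[(1E)-4-(bromomethyl)penta-1,4-dien-1-yl]-4-[(2S)-butan-2-yl]-2,2-dimethyl-1,3-dioxane | C=C(CBr)C/C=C/[C@H]1COC(C)(C)O[C@@H]1[C@@H](C)CC | intermediate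
13 | dilithium dianion of tert-butyl acetoacetate (dilithium 1-tert-butoxy-1,3-dioxobutane-2,4-diide) | [Li+].[Li+].[CH2-]C(=O)[CH-]C(=O)OC(C)(C)C | intermediate
14 | tert-butyl (8E)-9-[(4R,5S)-4-[(2S)-butan-2-yl]-2,2-dimethyl-1,3-dioxan-5-yl]-6-methylidene-3-oxonon-8-enoate | C=C(C/C=C/[C@H]1COC(C)(C)O[C@@H]1[C@@H](C)CC)CCC(=O)CC(=O)OC(C)(C)C | intermediate
15 | methyl (R)-3-hydroxybutanoate | C[C@@H](O)CC(=O)OC | starting material
16 | (8E)-9-[(4R,5S)-4-[(2S)-butan-2-yl]-2,2-dimethyl-1,3-dioxan-5-yl]-6-methylidenenona-1,8-diene-1,3-dione (acylketene) | C=C(C/C=C/[C@H]1COC(C)(C)O[C@@H]1[C@@H](C)CC)CCC(=O)C=C=O | intermediate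
17 | (2R)-4-methoxy-4-oxobutan-2-yl (8E)-9-[(4R,5S)-4-[(2S)-butan-2-yl]-2,2-dimethyl-1,3-dioxan-5-yl]-6-methylidene-3-oxonon-8-enoate | C=C(C/C=C/[C@H]1COC(C)(C)O[C@@H]1[C@@H](C)CC)CCC(=O)CC(=O)O[C@H](C)CC(=O)OC | intermediate
18 | (6R)-3-[(6E)-7-[(4R,5S)-4-[(2S)-butan-2-yl]-2,2-dimethyl-1,3-dioxan-5-yl]-4-methylidenehept-6-enoyl]-4-hydroxy-6-methyl-5,6-dihydro-2H-pyran-2-one | C=C(C/C=C/[C@H]1COC(C)(C)O[C@@H]1[C@@H](C)CC)CCC(=O)C1=C(O)C[C@@H](C)OC1=O | intermediate
19 | (6R)-4-hydroxy-3-[(6E,8S,9R,10S)-9-hydroxy-8-(hydroxymethyl)-10-methyl-4-methylidenedodec-6-enoyl]-6-methyl-5,6-dihydro-2H-pyran-2-one | C=C(C/C=C/[C@@H](CO)[C@H](O)[C@@H](C)CC)CCC(=O)C1=C(O)C[C@@H](C)OC1=O | intermediate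
20 | (2R,3E)-2-[(1R,2S)-1-hydroxy-2-methylbutyl]-9-[(6R)-4-hydroxy-6-methyl-2-oxo-5,6-dihydro-2H-pyran-3-yl]-6-methylidene-9-oxonon-3-enoic acid | C=C(C/C=C/[C@@H](C(=O)O)[C@H](O)[C@@H](C)CC)CCC(=O)C1=C(O)C[C@@H](C)OC1=O | target

Total step count: 10. Longest linear sequence: 10 steps (1 to 20); compounds 8, 10, 11 and 15 are commercial and enter directly.

Steps most likely to fail

Step 7. The linchpin may be substituted twice, boronate 9 may lose boron by protodeboronation, or the allylic bromide may be lost during the telescoped hand-over (substitution by fluoride or adventitious water). The fallback sets out from 9 and comes back to the route at 12. It uses a linchpin whose second electrophilic site is masked as an ester. Suzuki–Miyaura coupling of 9 with commercial ethyl 2-(bromomethyl)acrylate (Pd(PPh3)4, CsF, THF) should give ethyl (4E)-5-[(4R,5S)-4-[(2S)-butan-2-yl]-2,2-dimethyl-1,3-dioxan-5-yl]-2-methylidenepent-4-enoate F1. Reduction with iBu2AlH should give (4E)-5-[(4R,5S)-4-[(2S)-butan-2-yl]-2,2-dimethyl-1,3-dioxan-5-yl]-2-methylidenepent-4-en-1-ol F2. Appel bromination (CBr4, PPh3) should then give 12 as an isolated, purified compound, which is alkylated with dianion 13 as in step 7 to give 14.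

Step 10. The oxidant may attack the enolised tricarbonyl, the secondary carbinol may be over-oxidised, or the alkene may migrate into conjugation at the transient α-vinyl aldehyde. The fallback sets out from 17 and comes back at 20. It oxidises before the ring exists and closes the ring last. Aqueous AcOH on 17 should remove the acetonide and give (2R)-4-methoxy-4-oxobutan-2-yl (8E,10S,11R,12S)-11-hydroxy-10-(hydroxymethyl)-12-methyl-6-methylidene-3-oxotetradec-8-enoate F3. TEMPO/PhI(OAc)2 in MeCN/H2O should give (2R,3E)-2-[(1R,2S)-1-hydroxy-2-methylbutyl]-11-{[(2R)-4-methoxy-4-oxobutan-2-yl]oxy}-6-methylidene-9,11-dioxoundec-3-enoic acid F4. KOtBu (3.5 equiv) in THF/t-BuOH should then effect the Dieckmann cyclisation on the carboxylate, whose negative charge protects the α-stereocentre from enolisation, and acidification should give 20.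

Step 9. The acetoacetate may be lost from the β-acyloxy ester by E1cB elimination (crotonate formation), or retro-Claisen cleavage may compete with ring closure. The fallback sets out from 12 and comes back at 18. It attaches a preformed ring by O-acylation and acyl migration.
- Alkylation of crude 12 with the lithium enolate of ethyl acetate (LiN(iPr)2, THF, −78 °C) should give ethyl (6E)-7-[(4R,5S)-4-[(2S)-butan-2-yl]-2,2-dimethyl-1,3-dioxan-5-yl]-4-methylidenehept-6-enoate F5.
- LiOH in THF/H2O should give (6E)-7-[(4R,5S)-4-[(2S)-butan-2-yl]-2,2-dimethyl-1,3-dioxan-5-yl]-4-methylidenehept-6-enoic acid F6.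
- Separately, Claisen condensation of 15 with the lithium enolate of tert-butyl acetate should give tert-butyl (5R)-5-hydroxy-3-oxohexanoate F7, which CF3CO2H should lactonise to (6R)-4-hydroxy-6-methyl-5,6-dihydro-2H-pyran-2-one F8.
- Steglich coupling (DCC, DMAP) of F6 with F8 should give the enol ester (6R)-6-methyl-2-oxo-5,6-dihydro-2H-pyran-4-yl (6E)-7-[(4R,5S)-4-[(2S)-butan-2-yl]-2,2-dimethyl-1,3-dioxan-5-yl]-4-methylidenehept-6-enoate F9.
- Excess DMAP should rearrange F9 by a Fries-type O-to-C acyl shift to 18, and aqueous HCl as in step 9 should give 19.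

Further compounds
F1 | step 7 | ethyl (4E)-5-[(4R,5S)-4-[(2S)-butan-2-yl]-2,2-dimethyl-1,3-dioxan-5-yl]-2-methylidenepent-4-enoate | C=C(C/C=C/[C@H]1COC(C)(C)O[C@@H]1[C@@H](C)CC)C(=O)OCC
F2 | step 7 | (4E)-5-[(4R,5S)-4-[(2S)-butan-2-yl]-2,2-dimethyl-1,3-dioxan-5-yl]-2-methylidenepent-4-en-1-ol | C=C(CO)C/C=C/[C@H]1COC(C)(C)O[C@@H]1[C@@H](C)CC
F3 | step 10 | (2R)-4-methoxy-4-oxobutan-2-yl (8E,10S,11R,12S)-11-hydroxy-10-(hydroxymethyl)-12-methyl-6-methylidene-3-oxotetradec-8-enoate | C=C(C/C=C/[C@@H](CO)[C@H](O)[C@@H](C)CC)CCC(=O)CC(=O)O[C@H](C)CC(=O)OC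
F4 | step 10 | (2R,3E)-2-[(1R,2S)-1-hydroxy-2-methylbutyl]-11-{[(2R)-4-methoxy-4-oxobutan-2-yl]oxy}-6-methylidene-9,11-dioxoundec-3-enoic acid | C=C(C/C=C/[C@@H](C(=O)O)[C@H](O)[C@@H](C)CC)CCC(=O)CC(=O)O[C@H](C)CC(=O)OC
F5 | step 9 | ethyl (6E)-7-[(4R,5S)-4-[(2S)-butan-2-yl]-2,2-dimethyl-1,3-dioxan-5-yl]-4-methylidenehept-6-enoate | C=C(C/C=C/[C@H]1COC(C)(C)O[C@@H]1[C@@H](C)CC)CCC(=O)OCC
F6 | step 9 | (6E)-7-[(4R,5S)-4-[(2S)-butan-2-yl]-2,2-dimethyl-1,3-dioxan-5-yl]-4-methylidenehept-6-enoic acid | C=C(C/C=C/[C@H]1COC(C)(C)O[C@@H]1[C@@H](C)CC)CCC(=O)O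
F7 | step 9 | tert-butyl (5R)-5-hydroxy-3-oxohexanoate | C[C@@H](O)CC(=O)CC(=O)OC(C)(C)C
F8 | step 9 | (6R)-4-hydroxy-6-methyl-5,6-dihydro-2H-pyran-2-one | C[C@@H]1CC(O)=CC(=O)O1
F9 | step 9 | (6R)-6-methyl-2-oxo-5,6-dihydro-2H-pyran-4-yl (6E)-7-[(4R,5S)-4-[(2S)-butan-2-yl]-2,2-dimethyl-1,3-dioxan-5-yl]-4-methylidenehept-6-enoate | C=C(C/C=C/[C@H]1COC(C)(C)O[C@@H]1[C@@H](C)CC)CCC(=O)OC1=CC(=O)O[C@H](C)C1
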